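The readings are calculated with made-up constants; scatter was added.

Take the flask's solid charge as one whole and reckon every amount as a fraction of it.

| flask | solid substrate | partner | remark | time |
|---|---|---|---|---|
| teal | 0.050 M | 0.105 M | run made earlier |  |
| blue | 0.20 M | 0.105 M | run made earlier |  |
| violet | 0.10 M | 0.21 M | run made earlier |  |
| flask | 0.10 M | 0.105 M |  | 4.0 h |

| run | time / h | target / % | dissolved substrate / % |
|---|---|---|---|
| teal | 0.250 | 41.3 | 35.1 |
| teal | 0.667 | 65.5 | 20.2 |
| teal | 1.33 | 69.4 | 14.9 |
| teal | 2.00 | 69.5 | 16.6 |
| teal | 3.00 | 70.3 | 15.1 |
| teal | 4.00 | 70.5 | 16.2 |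
| teal | 5.00 | 71.3 | 14.2 |
| blue | 0.667 | 2.5 | 8.7 |
| blue | 1.33 | 0 | 10.3 |
| blue | 2.00 | 0.9 | 9.4 |
| blue | 3.00 | 0 | 10.4 |
| blue | 4.00 | 1.7 | 8.7 |
| blue | 5.00 | 0 | 7.8 |
| violet | 0.417 | 39.8 | 16.7 |
| violet | 1.33 | 53.5 | 7.7 |
| violet | 2.00 | 54.2 | 5.8 |
| violet | 3.00 | 51.8 | 5.5 |
| violet | 5.00 | 53.8 | 7.9 |

(scatter of a reading: 1 percentage point)

- solid, in amounts per volume of the solution: solid substrate
- at the start none of the solid substrate is in solution
- dissolved substrate means what is dissolved; the solid is not counted in it

* target at 4.0 h, in percent of the solid substrate charged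
* concentration of dissolved substrate in solution at 4.0 h, in percent of saturation

I suppose that what is missing from the teal and violet balances is solid joined to target, one of each, so a pair counts two parts of the charge. Target made is then half of the sum of one and target less dissolved substrate. Scaled by partner to this flask, teal gives 38.8% made and violet 36.6%. The blue level of dissolved substrate makes saturation 18.4% of the flask's charge.

Once partner stops, each pairing takes one target and one solid, so time drops out of their difference. Twice the mean made, plus saturation, less the whole, gives that difference, the margin: −6.19%.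

A negative margin means solid outlasts target, so my lower bound is 0% and the solution stays at 100% of saturation. For the upper bound, teal makes 0.290 h⁻¹ of the flask's charge, while blue holds 5.00% target beside about 1.06 charges of solid. If eating at least matches making, the pair rate is at least 5.46 h⁻¹. A level pair then falls under one over rate times hours. Teal's target levels off by about 1.33 h, so my bound is 6.85%.

The forecast gives 15% and 95%, above my bracket on target, and says “Some solid probably survives”. The flask gives 3.23% and 100%.

    solid substrate ⇌ dissolved substrate, rate k1*(cs1 - [dissolved substrate]) while solid is left; crystals form when [dissolved substrate] > cs1 (solubility = 18.0 mM, k = 0.789 min⁻¹)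
    dissolved substrate + partner → target (k = 1.73 L mol⁻¹ min⁻¹)
    partner → side product A (k = 0.00871 min⁻¹)
    2 solid substrate → self-condensation product (k = 3.16 × 10⁻⁴ L mol⁻¹ min⁻¹)
    partner → decomposed reagent (k = 0.0321 min⁻¹)
    solid substrate + target → side product B (k = 1.23 L mol⁻¹ min⁻¹)

In this flask target 3.23% and solid 3.31% stand level at 4.00 h, with partner, the limiting reagent, at 0%, beside a margin of −6.19%. Target sits this low in part through the low solubility of dissolved substrate together with the decomposition of partner: without that decomposition the run holds 50.3% target. The neighbour with 0.25 M of solid has a margin of −62.5%, and at 4.00 h it holds 58.6% solid and 0% target.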